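Readings and results were computed for substances that don't exist, and the scatter is random.

A leftover opens the reading: after 2.50 h the amber run shows 15 % starting material and 47 % target, so 38.0 % of the charge stands in neither column.

| flask | starting material | remark | time |
|---|---|---|---|
| amber | 1 M | run made earlier |  |
| red | 1.7 M | run made earlier |  |
| flask | 0.75 M |  | 2.5 h |

| run | time / h | target / % | starting material / % |
|---|---|---|---|
| amber | 0.667 | 9 | 59 |
| amber | 1.00 | 15 | 43 |
| amber | 1.50 | 25 | 29 |
| amber | 2.50 | 47 | 15 |
| red | 0.667 | 3 | 59 |
| red | 1.00 | 13 | 45 |
| red | 1.50 | 24 | 30 |
| red | 2.50 | 46 | 13 |

(each reading ± 1.5 percentage points)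

* the best time, 2.5 h at the latest, for target
* the amount of target, in percent of the starting material charged, at that time

- a reading or a percentage of target counts all its forms, free or not

Call that remainder G, the in-transit share (the gap in the mass balance). Down the amber table, G is 46.0 % at 1.50 h before it reaches 38.0 %. The red table, with its charge of 1.7 M, gives 46.0 % and 41.0 % at the same two times, so G at these two times differs between the two runs by at most 3 percentage points, with a scatter of 1.5 points on each reading.

Now follow one molecule: it leaves starting material, waits in G, then passes to target. Between those two times the amber run gains 22 points of target on a mean G, which gives 0.524 /h: this is the drain D, target gained per hour over the mean G, a molecule's chance per hour of passing on. The red run reads 0.506 /h.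

Reckoned here, D times G at the last amber reading is still 0.199 /h of the charge, so target is still climbing there. For the flask at 0.75 M this reckoning takes the limit, 2.5 h, and the mean of the two last readings, 46.5 %.

The forecast gives 2.5 h and 46.5 %: “still rising at the time limit”.

The flask gives 2.50 h and 46.2 %.

    intermediate → target (k = 1.40 × 10⁻⁴ /s)
    starting material → intermediate (k = 2.20 × 10⁻⁴ /s)
    crystals ⇌ target, rate k3*(cs3 - [target]) while solid is left; crystals form when [target] > cs3 (solubility = 27.0 mM, k = 0.0420 /s)

In the flask at the limit G is 40.0 %, and it is the intermediate, 40.0 %, which no column shows. Ten times the limit carries target in the flask to >99.9 %, so the forecast's amount belongs to this limit. A neighbour flask read at 4.00 h, 1.50 h past the limit, stands at 25.1 % intermediate, and D on the mean of the intermediate in the flask at the limit and in this neighbour brings target to 71.7 %; the neighbour flask holds 70.7 %.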